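The plan rests on cutting the C7–C11 bond (germacrane numbering), the β–α bond of the α-methylene-γ-butyrolactone ring. C7 sits between two oxygen-bearing carbons, C6 (lactone oxygen) and C8 (angelate oxygen). This array is read as a 2,3-epoxy alcohol opened at its inner carbon. The precursor is an acyclic trans C7–C8 epoxide whose C6 hydroxyl carries a diethylphosphonoacetate. One base-triggered operation opens the epoxide 5-exo with inversion at C7, closes the lactone and frees the C8 hydroxyl. Once formaldehyde is added, it also installs the C11=C13 methylene. A Ni/Cr coupling (C9–C10) and a ring-closing metathesis (C4=C5) then build the ten-membered cis,cis-diene ring.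

Key step: step 4

Remark on numbering: the ring is C1–C10. C14 is the formyl carbon on C10 and C15 the hydroxymethyl carbon on C4. C11, C12 and C13 are the lactone α-carbon, carbonyl and exocyclic methylene.
Remark on the chemistry: both ring alkenes are cis within the ring (their CIP descriptors are E only because of the oxygenated substituents). The 2-methylbutanoate is (R) as drawn. Angelic acid, (R)-2-methylbutanoic acid, Cy2BH and (−)-MIB are taken as purchasable.

Step 1
Reactants: 1 tert-butyldimethyl(prop-2-yn-1-yloxy)silane; 2 (E)-but-2-enal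
Product: 5 (2E,4R,5E)-1-(tert-butyldimethylsilyloxy)hepta-2,5-dien-4-ol, via alkenylborane 3 (not isolated), via alkenylzinc 4 (not isolated)
Conditions: Cy2BH, toluene, 0 °C to rt; Me2Zn, −78 °C; (−)-MIB [(2S)-3-exo-morpholinoisoborneol, 5 mol%], then 2, −30 to 0 °C; aq. NH4Cl
Reagents that add atoms: none
Why: Hydroboration gives the (E)-alkenylborane, boron–zinc exchange gives the alkenylzinc, and the amino-alcohol-catalysed asymmetric alkenylzinc addition sets C6 (R) in the facial sense that (−)-MIB shows in dialkylzinc additions.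

Step 2
Reactants: 5 (2E,4R,5E)-1-(tert-butyldimethylsilyloxy)hepta-2,5-dien-4-ol
Product: 6 (1R,2E)-1-[(2R,3R)-3-(tert-butyldimethylsilyloxymethyl)oxiran-2-yl]but-2-en-1-ol
Conditions: Ti(OiPr)4 (20 mol%), D-(−)-diisopropyl tartrate (24 mol%), t-BuOOH (1.1 equiv), 4 Å MS, CH2Cl2, −20 °C
Reagents that add atoms: tert-butyl hydroperoxide, CC(C)(C)OO
Why: Sharpless asymmetric epoxidation, in which D-(−)-tartrate makes the C7=C8 alkene of the (R)-carbinol the matched one and gives the anti epoxy alcohol (sets C7 and C8), while the propenyl alkene is mismatched and the minor (S)-carbinol is diverted to a separable constitutional isomer, which should raise the optical purity.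

Step 3
Reactants: 6 anti epoxy alcohol; 7 2-(diethoxyphosphoryl)acetic acid
Product: 8 (1R,2E)-1-[(2R,3R)-3-(tert-butyldimethylsilyloxymethyl)oxiran-2-yl]but-2-en-1-yl 2-(diethoxyphosphoryl)acetate
Conditions: DCC, DMAP (cat.), CH2Cl2, 0 °C to rt
Reagents that add atoms: none
Why: Steglich esterification of the secondary alcohol is near neutral, leaves epoxide and silyl ether untouched and changes no stereocenter.

Step 4
Reactants: 8 epoxy phosphonoacetate
Product: 10 (4R,5R)-4-[(1S)-2-(tert-butyldimethylsilyloxy)-1-hydroxyethyl]-3-methylidene-5-[(1E)-prop-1-enyl]oxolan-2-one, via phosphono lactone 9 (not isolated)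
Conditions: KOtBu (1.0 equiv), THF, 0 to 45 °C; then (CH2O)n, 0 °C to rt
Reagents that add atoms: formaldehyde (from paraformaldehyde), C=O
Why: Proposed new method: KOtBu deprotonates C11 of the phosphonoacetate, the phosphoryl-stabilised carbanion attacks C7 of the C7–C8 epoxide from the side opposite the C7–O bond, the released C8 alkoxide is quenched at once by the more acidic C11–H of 9, and the resulting phosphonate anion olefinates formaldehyde (Horner–Wadsworth–Emmons) to give the C11=C13 methylene and potassium diethyl phosphate, so the single equivalent of base is used up. The closest known reaction types are the telescoped intramolecular Michael/olefination of phosphonoacetates of γ-hydroxy enones, the intermolecular opening of epoxides by sodium triethyl phosphonoacetate to α-phosphono-γ-lactones, and the base-induced 5-exo closure of 2,3-epoxy alcohol carbamates at the inner carbon, whereas the ester-tethered carbon version on an epoxide has not been shown. The γ-lactone ring (O, C12, C11, C7, C6) closes in the 5-exo-tet mode, formally 5-(enolendo), which should be tolerated because the carbanion keeps its phosphoryl stabilisation while the ester carbonyl twists out of conjugation, as in the Michael variant. C7 is set by SN2 inversion of the epoxide carbon, C8 keeps its C–O bond and C6 is untouched, so the anti epoxy alcohol with a trans epoxide maps onto the trans-disubstituted lactone with the C8 oxygen configured as in the target. The step needs 5-exo over 6-endo attack, secured by the three-atom tether and the collinear trajectory available only at C7, and it needs the lactone to stay on the C6 oxygen, secured because the C8 alternative would be the cis-disubstituted lactone and no strong base remains.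

Step 5
Reactants: 10 hydroxy α-methylene lactone; 11 angelic acid [(2Z)-2-methylbut-2-enoic acid]
Product: 13 (1S)-2-(tert-butyldimethylsilyloxy)-1-{(2R,3S)-4-methylidene-5-oxo-2-[(1E)-prop-1-enyl]oxolan-3-yl}ethyl (2Z)-2-methylbut-2-enoate, via mixed anhydride 12 (not isolated)
Conditions: 2,4,6-trichlorobenzoyl chloride, Et3N, toluene, rt; then 10, 75 °C
Reagents that add atoms: none
Why: Yamaguchi-type mixed-anhydride esterification run without a nucleophilic catalyst is the established way to form angelates without Z to E isomerisation, and no stereocenter is touched.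

Step 6
Reactants: 13 C8 angelate silyl ether
Product: 14 (1S)-2-hydroxy-1-{(2R,3S)-4-methylidene-5-oxo-2-[(1E)-prop-1-enyl]oxolan-3-yl}ethyl (2Z)-2-methylbut-2-enoate
Conditions: HF·pyridine, pyridine, THF, 0 °C
Reagents that add atoms: none
Why: Fluoride desilylation under buffered, weakly acidic conditions frees the primary C9 alcohol while keeping 1,2-migration of the hindered angelate slow.

Step 7
Reactants: 14 C9 alcohol
Product: 15 (1S)-2-oxo-1-{(2R,3S)-4-methylidene-5-oxo-2-[(1E)-prop-1-enyl]oxolan-3-yl}ethyl (2Z)-2-methylbut-2-enoate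
Conditions: Dess–Martin periodinane, CH2Cl2, 0 °C to rt
Reagents that add atoms: none
Why: Dess–Martin oxidation is fast and non-basic, so the α-acyloxy aldehyde should form without epimerisation at C8.

Step 8
Reactants: 16 2-methylidenepropane-1,3-diol
Product: 17 2-(tert-butyldimethylsilyloxymethyl)prop-2-en-1-ol
Conditions: NaH (1.0 equiv), THF, 0 °C; TBSCl (1.0 equiv), rt
Reagents that add atoms: tert-butyldimethylsilyl chloride, CC(C)(C)[Si](C)(C)Cl
Why: Monosilylation of the symmetric diol through its sparingly soluble monosodium alkoxide is a standard desymmetrising silyl ether formation.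

Step 9
Reactants: 17 monosilylated diol
Product: 19 ethyl 4-(tert-butyldimethylsilyloxymethyl)pent-4-enoate, via ketene acetal 18 (not isolated)
Conditions: MeC(OEt)3, EtCO2H (cat.), 140 °C, EtOH distilled off
Reagents that add atoms: triethyl orthoacetate, CC(OCC)(OCC)OCC
Why: Johnson–Claisen rearrangement, whose [3,3] shift forms the C2–C3 bond and regenerates a 1,1-disubstituted alkene at C4.

Step 10
Reactants: 19 pentenoate
Product: 20 4-(tert-butyldimethylsilyloxymethyl)pent-4-enal
Conditions: DIBAL-H (1.05 equiv), CH2Cl2, −78 °C; aqueous work-up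
Reagents that add atoms: none
Why: Partial DIBAL-H reduction stops at the aluminium hemiacetal at low temperature and releases the aldehyde on work-up.

Step 11
Reactants: 20 pentenal
Product: 21 ethyl (2Z)-6-(tert-butyldimethylsilyloxymethyl)-2-iodohepta-2,6-dienoate
Conditions: Ph3P=CHCO2Et, NIS, CH2Cl2, −20 °C; then 20, −20 °C to rt
Reagents that add atoms: ethyl (triphenylphosphoranylidene)acetate, CCOC(=O)C=P(c1ccccc1)(c1ccccc1)c1ccccc1; N-iodosuccinimide, O=C1CCC(=O)N1I
Why: Wittig olefination with the iodo ylide made in situ places the ester trans to the chain, as stabilised ylides do, and so fixes the C1=C10 geometry as the (Z)-α-iodo enoate.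

Step 12
Reactants: 21 iodo enoate
Product: 22 (2Z)-6-(tert-butyldimethylsilyloxymethyl)-2-iodohepta-2,6-dien-1-ol
Conditions: DIBAL-H (2.2 equiv), CH2Cl2, −78 °C; aqueous work-up
Reagents that add atoms: none
Why: DIBAL-H 1,2-reduction of the enoate gives the allylic alcohol and leaves the alkenyl iodide and its geometry intact at low temperature.

Step 13
Reactants: 22 iodo allylic alcohol
Product: 23 (2Z)-6-(tert-butyldimethylsilyloxymethyl)-2-iodo-1-(triethylsilyloxy)hepta-2,6-diene
Conditions: TESCl, imidazole, CH2Cl2, 0 °C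
Reagents that add atoms: triethylsilyl chloride, CC[Si](CC)(CC)Cl
Why: Silyl ether formation with TES gives a C14 protecting group that can later be removed beside the primary TBS ether at C15.

Step 14
Reactants: 15 C9 aldehyde; 23 alkenyl iodide
Product: 25 seco alcohol (6R,7S,8S,9R) with free C9 hydroxyl, C8 angelate and the (Z)-alkenyl chain C10(CH2OTES)=C1H–C2H2–C3H2–C4(=CH2)CH2OTBS, via alkenylchromium 24 (not isolated)
Conditions: CrCl2 (4 equiv), NiCl2 (1 mol%), DMSO, rt
Reagents that add atoms: none
Why: Nozaki–Hiyama–Kishi coupling, in which the alkenylchromium species forms with retention of geometry and adds only to the aldehyde beside lactone and esters, and polar Felkin–Anh control by the C8 acyloxy group should favour the 8,9-anti (9R) alcohol.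

Step 15
Reactants: 25 seco alcohol; 26 (R)-2-methylbutanoic acid
Product: 27 seco diester (6R,7S,8S,9R), C9 (2R)-2-methylbutanoate of 25
Conditions: DCC, DMAP (cat.), CH2Cl2, 0 °C to rt
Reagents that add atoms: none
Why: Steglich esterification acylates the allylic alcohol with retention at C9, and carbodiimide activation avoids a ketene pathway, so the α-stereocenter of the acyl group is kept.

Step 16
Reactants: 27 seco diester
Product: 28 seco C14 allylic alcohol (TES removed, TBS kept)
Conditions: PPTS (cat.), MeOH/CH2Cl2, 0 °C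
Reagents that add atoms: none
Why: Acid-catalysed methanolysis distinguishes the two primary silyl ethers by size and should cleave only the TES group.

Step 17
Reactants: 28 seco C14 alcohol
Product: 29 seco enal (C14 aldehyde, CIP 1(10)E)
Conditions: Dess–Martin periodinane, CH2Cl2, 0 °C to rt
Reagents that add atoms: none
Why: Dess–Martin oxidation of the primary allylic alcohol gives the enal in its thermodynamically preferred geometry and turns C1=C10 into an electron-poor alkene before metathesis.

Step 18
Reactants: 29 seco enal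
Product: 30 15-O-TBS ether of the target (ten-membered ring closed)
Conditions: second-generation Hoveyda–Grubbs catalyst (15 mol%), 1,4-benzoquinone (cat.), toluene (0.5 mM), 80 °C, argon sparge
Reagents that add atoms: none
Why: Ring-closing metathesis, in which ruthenium should load at the propenyl group and close on the 1,1-disubstituted C4 alkene with loss of propene, the ten-membered ring favours the ring-cis C4=C5 geometry, the enal, angelate and α-methylene lactone alkenes are electron-poor spectators, and the trans-lactone plus the ring-cis enal pre-bend the chain.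

Step 19
Reactants: 30 15-O-TBS ether
Product: 31 target, (6R,7S,8S,9R)-8-angeloyloxy-15-hydroxy-9-[(2R)-2-methylbutanoyloxy]-14-oxogermacra-1(10),4,11(13)-trien-12,6-olide
Conditions: HF·pyridine, THF, 0 °C to rt
Reagents that add atoms: none
Why: Fluoride desilylation under weakly acidic conditions frees C15–OH without harming the enal, the two esters or the α-methylene lactone.

Compound list
1 | tert-butyldimethyl(prop-2-yn-1-yloxy)silane | C#CCO[Si](C)(C)C(C)(C)C | starting material
2 | (E)-but-2-enal | C/C=C/C=O | starting material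
3 | (E)-[3-(tert-butyldimethylsilyloxy)prop-1-enyl]dicyclohexylborane | CC(C)(C)[Si](C)(C)OC/C=C/B(C1CCCCC1)C1CCCCC1 | intermediate
4 | (E)-[3-(tert-butyldimethylsilyloxy)prop-1-enyl](methyl)zinc | CC(C)(C)[Si](C)(C)OC/C=C/[Zn]C | intermediate
5 | (2E,4R,5E)-1-(tert-butyldimethylsilyloxy)hepta-2,5-dien-4-ol | C/C=C/[C@@H](O)/C=C/CO[Si](C)(C)C(C)(C)C | intermediate
6 | (1R,2E)-1-[(2R,3R)-3-(tert-butyldimethylsilyloxymethyl)oxiran-2-yl]but-2-en-1-ol | C/C=C/[C@@H](O)[C@H]1O[C@@H]1CO[Si](C)(C)C(C)(C)C | intermediate
7 | 2-(diethoxyphosphoryl)acetic acid | CCOP(=O)(CC(=O)O)OCC | starting material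
8 | (1R,2E)-1-[(2R,3R)-3-(tert-butyldimethylsilyloxymethyl)oxiran-2-yl]but-2-en-1-yl 2-(diethoxyphosphoryl)acetate | C/C=C/[C@@H](OC(=O)CP(=O)(OCC)OCC)[C@H]1O[C@@H]1CO[Si](C)(C)C(C)(C)C | intermediate
9 | 3-(diethoxyphosphoryl) analogue of 10 (C6, C7, C8 as in 10, C11 unassigned, present as its potassium salt) | CCOP(=O)(OCC)C1C(=O)O[C@H](/C=C/C)[C@H]1[C@H](O)CO[Si](C)(C)C(C)(C)C | intermediate
10 | (4R,5R)-4-[(1S)-2-(tert-butyldimethylsilyloxy)-1-hydroxyethyl]-3-methylidene-5-[(1E)-prop-1-enyl]oxolan-2-one | C=C1C(=O)O[C@H](/C=C/C)[C@H]1[C@H](O)CO[Si](C)(C)C(C)(C)C | intermediate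
11 | angelic acid, (2Z)-2-methylbut-2-enoic acid | C/C=C(/C)C(=O)O | starting material
12 | (2Z)-2-methylbut-2-enoic 2,4,6-trichlorobenzoic anhydride | C/C=C(/C)C(=O)OC(=O)c1c(Cl)cc(Cl)cc1Cl | intermediate
13 | (1S)-2-(tert-butyldimethylsilyloxy)-1-{(2R,3S)-4-methylidene-5-oxo-2-[(1E)-prop-1-enyl]oxolan-3-yl}ethyl (2Z)-2-methylbut-2-enoate | C=C1C(=O)O[C@H](/C=C/C)[C@H]1[C@H](OC(=O)/C(C)=C\C)CO[Si](C)(C)C(C)(C)C | intermediate
14 | (1S)-2-hydroxy-1-{(2R,3S)-4-methylidene-5-oxo-2-[(1E)-prop-1-enyl]oxolan-3-yl}ethyl (2Z)-2-methylbut-2-enoate | C=C1C(=O)O[C@H](/C=C/C)[C@H]1[C@H](OC(=O)/C(C)=C\C)CO | intermediate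
15 | (1S)-2-oxo-1-{(2R,3S)-4-methylidene-5-oxo-2-[(1E)-prop-1-enyl]oxolan-3-yl}ethyl (2Z)-2-methylbut-2-enoate | C=C1C(=O)O[C@H](/C=C/C)[C@H]1[C@H](OC(=O)/C(C)=C\C)C=O | intermediate
16 | 2-methylidenepropane-1,3-diol | C=C(CO)CO | starting material
17 | 2-(tert-butyldimethylsilyloxymethyl)prop-2-en-1-ol | C=C(CO)CO[Si](C)(C)C(C)(C)C | intermediate
18 | mixed ketene acetal, 1-ethoxyvinyl ether of 17 | C=C(OCC)OCC(=C)CO[Si](C)(C)C(C)(C)C | intermediate
19 | ethyl 4-(tert-butyldimethylsilyloxymethyl)pent-4-enoate | CCOC(=O)CCC(=C)CO[Si](C)(C)C(C)(C)C | intermediate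
20 | 4-(tert-butyldimethylsilyloxymethyl)pent-4-enal | O=CCCC(=C)CO[Si](C)(C)C(C)(C)C | intermediate
21 | ethyl (2Z)-6-(tert-butyldimethylsilyloxymethyl)-2-iodohepta-2,6-dienoate | CCOC(=O)/C(I)=C/CCC(=C)CO[Si](C)(C)C(C)(C)C | intermediate
22 | (2Z)-6-(tert-butyldimethylsilyloxymethyl)-2-iodohepta-2,6-dien-1-ol | OC/C(I)=C/CCC(=C)CO[Si](C)(C)C(C)(C)C | intermediate
23 | (2Z)-6-(tert-butyldimethylsilyloxymethyl)-2-iodo-1-(triethylsilyloxy)hepta-2,6-diene | CC[Si](CC)(CC)OC/C(I)=C/CCC(=C)CO[Si](C)(C)C(C)(C)C | intermediate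
24 | alkenylchromium dichloride from 23 (geometry retained) | C=C(CO[Si](C)(C)C(C)(C)C)CC/C=C(/CO[Si](CC)(CC)CC)[Cr](Cl)Cl | intermediate
25 | seco alcohol (6R,7S,8S,9R): lactone of 13 with C8 angelate, free C9–OH and (Z)-C10(CH2OTES)=C1H–CH2CH2–C4(=CH2)CH2OTBS | C=C1C(=O)O[C@H](/C=C/C)[C@H]1[C@H](OC(=O)/C(C)=C\C)[C@H](O)/C(CO[Si](CC)(CC)CC)=C\CCC(=C)CO[Si](C)(C)C(C)(C)C | intermediate
26 | (R)-2-methylbutanoic acid | CC[C@@H](C)C(=O)O | starting material
27 | seco diester (6R,7S,8S,9R): C9 (2R)-2-methylbutanoate of 25 | C=C1C(=O)O[C@H](/C=C/C)[C@H]1[C@H](OC(=O)/C(C)=C\C)[C@H](OC(=O)[C@H](C)CC)/C(CO[Si](CC)(CC)CC)=C\CCC(=C)CO[Si](C)(C)C(C)(C)C | intermediate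
28 | seco C14 allylic alcohol (27 without TES) | C=C1C(=O)O[C@H](/C=C/C)[C@H]1[C@H](OC(=O)/C(C)=C\C)[C@H](OC(=O)[C@H](C)CC)/C(CO)=C\CCC(=C)CO[Si](C)(C)C(C)(C)C | intermediate
29 | seco enal (C14 aldehyde, C2 trans to CHO) | C=C1C(=O)O[C@H](/C=C/C)[C@H]1[C@H](OC(=O)/C(C)=C\C)[C@H](OC(=O)[C@H](C)CC)/C(C=O)=C\CCC(=C)CO[Si](C)(C)C(C)(C)C | intermediate
30 | 15-O-tert-butyldimethylsilyl ether of the target | C=C1C(=O)O[C@@H]2/C=C(/CO[Si](C)(C)C(C)(C)C)CC/C=C(/C=O)[C@@H](OC(=O)[C@H](C)CC)[C@@H](OC(=O)/C(C)=C\C)[C@@H]12 | intermediate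
31 | (6R,7S,8S,9R)-8-angeloyloxy-15-hydroxy-9-[(2R)-2-methylbutanoyloxy]-14-oxogermacra-1(10),4,11(13)-trien-12,6-olide, both ring alkenes ring-cis | C=C1C(=O)O[C@@H]2/C=C(/CO)CC/C=C(/C=O)[C@@H](OC(=O)[C@H](C)CC)[C@@H](OC(=O)/C(C)=C\C)[C@@H]12 | target

Total steps: 19. Longest linear sequence: 13 steps (steps 1–7, then 14–19).

Steps most likely to fail

1. Step 4.
- What may go wrong: the stabilised carbanion may be too weak a nucleophile for an unactivated disubstituted epoxide. The ester tether may also fail to reach the backside trajectory, so that on heating silyl migration or decomposition takes over.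
- Fallback: the same bond is closed by a radical on an ether tether, using known chemistry. It sets out from 6 and comes back at 13.
- O-Propargylation (NaH, propargyl bromide, THF) gives propargyl ether F1.
- Cp2TiCl (trivalent titanium, made from Cp2TiCl2 and Zn dust, THF, rt) opens the epoxide homolytically (RajanBabu–Nugent reaction). The C7 radical closes 5-exo-dig on the alkyne.
- Hydrogen abstraction and acidic work-up give methylidene tetrahydrofuran alcohol F2. Its C6 and C7 substituents are trans for steric reasons, and C8 is retained.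
- Angeloylation as in step 5 gives methylidene tetrahydrofuran angelate F3.
- Allylic oxidation of the ring CH2 (C12) with CrO3·(pyridine)2 in CH2Cl2 leads to 13.

2. Step 18.
- What may go wrong: oligomerisation by cross metathesis may outrun closure of the strained ten-membered ring, or ruthenium may close on another alkene of the chain.
- Fallback: the order of the two unions is reversed, so that the ring is closed at C9–C10 instead. It sets out from 15 and 23 and comes back at 30.
- Cross metathesis (second-generation Hoveyda–Grubbs catalyst, CH2Cl2, 40 °C, excess 23) forms C4=C5 without ring strain. The isomer with C15 trans to C6 is separated as seco iodo aldehyde F4.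
- CrCl2/NiCl2 in DMSO at high dilution converts F4 through alkenylchromium species F5 into macrocyclic alcohol F6 (intramolecular Nozaki–Hiyama–Kishi reaction).
- Esterification with 26 as in step 15 gives macrocyclic diester F7.
- Methanolysis of the TES ether as in step 16 gives macrocyclic allylic alcohol F8.
- Dess–Martin oxidation of F8 gives 30.

3. Step 14.
- What may go wrong: facial selectivity at the α-acyloxy aldehyde may be poor, because substrate control is the only control element.
- Fallback: C9 is set by reagent-controlled reduction instead of by addition. It sets out from 25 (as its mixture of C9 epimers) and comes back at 25.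
- Dess–Martin oxidation gives enone F9.
- Corey–Bakshi–Shibata reduction follows with (R)-2-methyl-CBS-oxazaborolidine and catecholborane in toluene at −78 °C.
- In that reduction the fully substituted alkenyl flank C10 should act as the large group, which should return the (9R) alcohol 25.

Further compounds
F1 | step 4 | propargyl ether of 6, (1R,2E)-1-[(2R,3R)-3-(tert-butyldimethylsilyloxymethyl)oxiran-2-yl]but-2-en-1-yl prop-2-ynyl ether | C/C=C/[C@@H](OCC#C)[C@H]1O[C@@H]1CO[Si](C)(C)C(C)(C)C
F2 | step 4 | 12-deoxo analogue of 10 (3-methylidene tetrahydrofuran, C6, C7, C8 as in 10) | C=C1CO[C@H](/C=C/C)[C@H]1[C@H](O)CO[Si](C)(C)C(C)(C)C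
F3 | step 4 | 12-deoxo analogue of 13 (C8 angelate of F2) | C=C1CO[C@H](/C=C/C)[C@H]1[C@H](OC(=O)/C(C)=C\C)CO[Si](C)(C)C(C)(C)C
F4 | step 18 | seco iodo aldehyde with C4=C5 in place (C15 trans to C6), C9 aldehyde and (Z)-C10 iodide | C=C1C(=O)O[C@H](/C=C(/CO[Si](C)(C)C(C)(C)C)CC/C=C(/CO[Si](CC)(CC)CC)I)[C@H]1[C@H](OC(=O)/C(C)=C\C)C=O
F5 | step 18 | alkenylchromium dichloride from F4 | C=C1C(=O)O[C@H](/C=C(/CO[Si](C)(C)C(C)(C)C)CC/C=C(/CO[Si](CC)(CC)CC)[Cr](Cl)Cl)[C@H]1[C@H](OC(=O)/C(C)=C\C)C=O
F6 | step 18 | macrocyclic (9R) alcohol, 14-O-TES, 15-O-TBS, C8 angelate | C=C1C(=O)O[C@@H]2/C=C(/CO[Si](C)(C)C(C)(C)C)CC/C=C(/CO[Si](CC)(CC)CC)[C@@H](O)[C@@H](OC(=O)/C(C)=C\C)[C@@H]12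
F7 | step 18 | macrocyclic diester, C9 (2R)-2-methylbutanoate of F6 | C=C1C(=O)O[C@@H]2/C=C(/CO[Si](C)(C)C(C)(C)C)CC/C=C(/CO[Si](CC)(CC)CC)[C@@H](OC(=O)[C@H](C)CC)[C@@H](OC(=O)/C(C)=C\C)[C@@H]12
F8 | step 18 | macrocyclic C14 allylic alcohol (F7 without TES) | C=C1C(=O)O[C@@H]2/C=C(/CO[Si](C)(C)C(C)(C)C)CC/C=C(/CO)[C@@H](OC(=O)[C@H](C)CC)[C@@H](OC(=O)/C(C)=C\C)[C@@H]12
F9 | step 14 | C9 enone from 25 | C=C1C(=O)O[C@H](/C=C/C)[C@H]1[C@H](OC(=O)/C(C)=C\C)C(=O)/C(CO[Si](CC)(CC)CC)=C\CCC(=C)CO[Si](C)(C)C(C)(C)C
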